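Atom labels follow the benzofuran numbering of the target throughout (O1, C2 aryl, C3 methyl, C3a quaternary, C4–C7, C7a; ring A the carbocycle, ring B the oxygen ring). Ar = 3,4,5-trimethoxyphenyl.

## The problem

The target 26 is a 3a-allyl-3,3a-dihydrobenzofuran-6(2H)-one. Ring B (O1–C2–C3–C3a–C7a) is fused to ring A (C3a–C4–C5–C6–C7–C7a) through the quaternary sp3 carbon C3a and the sp2 carbon C7a. Ring A is a cross-conjugated 2-methoxycyclohexa-2,5-dienone whose C7=C7a bond is also the enol ether of ring B. There are three contiguous stereocentres, C2 (aryl), C3 (methyl) and C3a (allyl), with aryl and methyl cis, allyl trans to methyl, and absolute configuration 2R,3S,3aS. C2 and C3 are a syn aryl carbinol/methyl pair that a reagent-controlled carbonyl addition can set; once they sit cis on a five-membered ring they block one face and can dictate C3a, which cannot be corrected later. The dienone with its allyl group (acid-induced allyl migration and aromatisation), the enol ether, the terminal alkene and the electron-rich benzylic ether at C2 all argue for bringing ring A to its final oxidation level late and without acid. The feature that opens the synthesis is that C5 and C6 are adjacent and both oxygenated, an acyloin pattern, so both can start as aldehyde carbons of like polarity and be joined after polarity reversal of one. Because C3a is quaternary and C7 is sp2, the derived 1,2-dione can enolise only toward C4, which is where the methyl ether must end. A hidden demand follows: C6 must lie on the C3a side of the exocyclic C7=C7a bond (E), the sterically disfavoured geometry, so the enal has to be assembled under kinetic control.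

## Retrosynthesis

**Methyl ether and oxidation level of C5/C6.** The O–CH3 bond on C5 is cut first: 26 comes from diosphenol 25 by O-methylation. 25 is the only possible enol of 1,2-dione 24, which is the oxidation product of acyloin 23. Against carrying a methoxy enol ether through the route, this keeps the acid-sensitive dienone out of all but the last two steps. The forward steps need only be mild: an alcohol oxidation that spares alkene and arene, and methylation on oxygen.

**C5–C6 bond (key cut).** Cutting C5–C6 in 23 opens ring A and gives dialdehyde 22. The neighbouring cuts are poorer: C4–C5 or C6–C7 are aldol or acylation cuts that still leave a 1,2-dioxygenated fragment to be made, and C3a–C4 gives up the quaternary centre. The C5–C6 cut turns both oxygenated carbons into the same functional group and leaves a monocyclic oxolane with no stereocentre in the part to be closed. The forward reaction must make an acyl anion equivalent at C5 from the aliphatic aldehyde, add it to the C6 carbonyl in a six-membered closure, and find C6 on the C3a side of the double bond.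

**The E enal: O1–C7a and C7–C6 bonds.** 22 is traced through diol 21 and silyl ether 20 to ester 19; these are oxidation-level changes only. In 19 the O1–C7a and C7–C6 bonds are cut together, giving acyclic alkynol 18. A shorter neighbour would be methylenation of lactone 16 followed by Vilsmeier–Haack formylation, but that places the formyl carbon under thermodynamic control, away from the quaternary carbon, where it cannot reach C5. Anti-oxypalladation of the alkyne puts the metal, and hence the ester carbon, trans to O1, a kinetic outcome. The forward step needs attack by the C2 hydroxyl only (so the C5 oxygen stays silylated) and carbonylative capture faster than any other fate of the alkenylpalladium.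

**C7a≡C7.** The terminal carbon C7 of 18 is removed by reversing a one-carbon alkyne homologation of the aldehyde masked in lactol 17, the reduction product of lactone 16. This returns C7a to the carboxyl level and O1 to a ring, which is the template needed for C3a. The forward homologation acts on a neopentyl aldehyde with no α-hydrogen and frees the C2 hydroxyl at the same time.

**The two C3a–carbon bonds.** Both substituents on C3a in 16 are cut: allyl back to allyl bromide 14 and lactone 13, the silyloxyethyl arm back to triflate 11 (from alcohol 10) and lactone 9. The order is fixed by the target: the second electrophile enters anti to the cis C4-methyl and C5-aryl groups of the lactone, and allyl must end trans to methyl, so allyl goes in last. Building the quaternary carbon on an open chain would offer no such bias. 9 carries only the C2/C3 pair.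

**C2–C3 bond.** 9 is the oxidative lactonisation product of diol 7, which comes from alkene 5 by hydroboration. Cutting C2–C3 in 5 gives aldehyde 1 and a crotyl unit from cis-2-butene 2, delivered by borane 4. This sets both stereocentres and the absolute configuration in one reagent-controlled step. A carbene-catalysed homoenolate annulation of 1 would reach the cis lactone in one step, but not dependably as one enantiomer.

## Roads not taken

**Alternative 1:** The C3 methyl is traced to a cyclopropane methylene. The enol ether A1 (C2=C3 double bond, dienone complete) would be cyclopropanated with CF3CO2ZnCH2I (from Et2Zn, CH2I2 and CF3CO2H) anti to the allyl group to give A2, and the C2–CH2 bond would then be cleaved to reveal the methyl group and C2–H.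
- Merits: A1 is flat apart from C3a, C3 follows from C3a by facial control, ring A needs no late redox chemistry, and on paper the route is shorter than the chosen one.
- Weak points: A1 offers four C=C bonds to an electrophilic carbenoid, and the C4=C5 methoxy enol ether competes with C2=C3.
- In A2 the methylene and the aryl group lie on opposite faces of ring B, so cleavage with retention gives the C2 epimer; the cis aryl/methyl pair needs net inversion at C2.
- An ionic opening with hydride delivery would need acid, which a 3a-allyl dienone tolerates badly; hydrogenolysis endangers the allyl group and the dienone.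
- The absolute configuration at C3a must still come from a separate asymmetric step.
- Comparison: Alternative 1 is better in step count and in ring A handling. The chosen plan sets against this that every stereocentre has a predictable origin and the dienone is exposed only at the end.

**Alternative 2:** The O1–C7a bond is cut. The symmetric 2,6-dimethoxycyclohexa-2,5-dienone A3, with allyl and the hydroxy side chain on the same carbon, would close by 5-exo-trig oxa-Michael addition of the C2 hydroxyl to one of two diastereotopic β-carbons, giving cis-fused A4 and fixing C3a.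
- Merits: the quaternary carbon is made as a non-stereogenic centre, ring A is present from the start so no alkene-geometry problem arises, and the reversible closure allows thermodynamic selection. In these respects it is better than the chosen plan.
- Weak points: the choice between the two enone arms rests only on the acyclic C2/C3 pair, and the target needs the more crowded outcome, with the ring A arm cis to methyl and aryl.
- A4 carries one methoxy group too many. Base returns A4 to A3 by retro-Michael opening, so removing methanol across C7–C7a needs a detour of reductive loss of the α-methoxy group and then dehydrogenation.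
- A3 itself requires an alkylative dearomatisation with a stereodefined side chain.
- Comparison: the chosen plan is longer, but sets C3a by an enolate alkylation with a clear facial bias and arrives at the exact oxidation level.

**Alternative 3:** The C3a–C7a bond is cut. Thermolysis of the 4-alkenyl-4-methoxycyclobutenone A5 would open it to a dienylketene, which closes by 6π electrocyclisation to the 6,6-disubstituted cyclohexa-2,4-dienone A6. Desilylation and vinylogous transesterification onto C7a would then form ring B.
- Merits: very convergent, and ring A arrives with its full oxygen pattern from a squarate; here it is ahead of the chosen plan.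
- Weak points: C3a is created in the electrocyclisation, under the influence only of the adjacent acyclic C3 centre and the geometry of a trisubstituted alkene that must itself be made stereodefined.
- A6 cannot tautomerise to a phenol and can reopen or dimerise.
- The later isopropoxy-to-O1 transposition needs acid on an allyl dienone.
- Comparison: the chosen plan gives up convergence for a ring-based, predictable setting of C3a.

Key step: step 13

## Route

Assumption: alcohol 10 (the mono-silyl ether of ethylene glycol) is taken as purchasable; 23 is carried on as a mixture of C6 epimers, which is immaterial because step 14 removes that centre.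

Step 1
Reactants: 1 3,4,5-trimethoxybenzaldehyde; 2 cis-2-butene
Product: 5 (1R,2S)-2-methyl-1-(3,4,5-trimethoxyphenyl)but-3-en-1-ol, via (Z)-crotylpotassium 3 (not isolated), via (Z)-crotylbis(isopinocampheyl)borane 4 (not isolated)
Conditions: n-BuLi, KOt-Bu, THF, −78 to −45 °C; (+)-Ipc2BOMe, −78 °C; BF3·OEt2, then 1, −78 °C; NaOH, H2O2, 23 °C
Reagents that add atoms: none
Why: Brown asymmetric crotylboration through a closed chair transition state; the Z crotyl geometry gives the syn (C2/C3) pair and the isopinocampheyl groups of the (−)-α-pinene series select the aldehyde face that leads to the 1R carbinol.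

Step 2
Reactants: 5 (1R,2S)-2-methyl-1-(3,4,5-trimethoxyphenyl)but-3-en-1-ol
Product: 7 (1R,2S)-2-methyl-1-(3,4,5-trimethoxyphenyl)butane-1,4-diol, via O,C-bis(9-BBN) adduct 6 (not isolated)
Conditions: 9-BBN (2.5 equiv), THF, 0 to 23 °C; NaOH, H2O2, 0 °C
Reagents that add atoms: hydrogen peroxide, OO
Why: Anti-Markovnikov hydroboration–oxidation of a monosubstituted alkene; no stereocentre is touched.

Step 3
Reactants: 7 (1R,2S)-2-methyl-1-(3,4,5-trimethoxyphenyl)butane-1,4-diol
Product: 9 (4S,5R)-4-methyl-5-(3,4,5-trimethoxyphenyl)oxolan-2-one, via lactol 8 (not isolated)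
Conditions: 2,2,6,6-tetramethylpiperidin-1-oxyl (cat.), PhI(OAc)2, CH2Cl2, 23 °C
Reagents that add atoms: none
Why: Oxidative lactonisation of a 1,4-diol: the oxoammonium oxidant takes the primary alcohol first, the hydroxy aldehyde closes to lactol 8, and this is oxidised on to the cis lactone.

Step 4
Reactants: 10 2-(tert-butyldiphenylsilyloxy)ethanol
Product: 11 2-(tert-butyldiphenylsilyloxy)ethyl trifluoromethanesulfonate
Conditions: Tf2O, 2,6-lutidine, CH2Cl2, −78 °C; used at once
Reagents that add atoms: trifluoromethanesulfonic anhydride, O=S(=O)(OS(=O)(=O)C(F)(F)F)C(F)(F)F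
Why: Sulfonylation of a primary alcohol; the triflate is chosen because β-silyloxyethyl halides alkylate lactone enolates sluggishly.

Step 5
Reactants: 9 (4S,5R)-4-methyl-5-(3,4,5-trimethoxyphenyl)oxolan-2-one; 11 2-(tert-butyldiphenylsilyloxy)ethyl trifluoromethanesulfonate
Product: 13 (3S,4S,5R)-3-[2-(tert-butyldiphenylsilyloxy)ethyl]-4-methyl-5-(3,4,5-trimethoxyphenyl)oxolan-2-one, via lithium enolate 12 (not isolated)
Conditions: LiN(i-Pr)2, THF, −78 °C; then 11, −78 to −40 °C
Reagents that add atoms: none
Why: Kinetic lactone enolate alkylation with a primary triflate; the arm should enter anti to the C4 methyl, but this centre is flattened again in step 6, so its configuration does not matter.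

Step 6
Reactants: 13 (3S,4S,5R)-3-[2-(tert-butyldiphenylsilyloxy)ethyl]-4-methyl-5-(3,4,5-trimethoxyphenyl)oxolan-2-one; 14 allyl bromide
Product: 16 (3R,4S,5R)-3-allyl-3-[2-(tert-butyldiphenylsilyloxy)ethyl]-4-methyl-5-(3,4,5-trimethoxyphenyl)oxolan-2-one, via lithium enolate 15 (not isolated)
Conditions: LiN(i-Pr)2, THF, −78 °C; then 14, −78 to −20 °C
Reagents that add atoms: none
Why: Alkylation of a fully substituted lactone enolate; the cis methyl and aryl groups shield the same face, so allyl bromide should add from the other face, which sets C3a with allyl trans to methyl (1,2-induction from C3).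

Step 7
Reactants: 16 (3R,4S,5R)-3-allyl-3-[2-(tert-butyldiphenylsilyloxy)ethyl]-4-methyl-5-(3,4,5-trimethoxyphenyl)oxolan-2-one
Product: 17 (3R,4S,5R)-3-allyl-3-[2-(tert-butyldiphenylsilyloxy)ethyl]-4-methyl-5-(3,4,5-trimethoxyphenyl)oxolan-2-ol (both anomers)
Conditions: i-Bu2AlH, CH2Cl2, −78 °C; aq. KNaC4H4O6
Reagents that add atoms: none
Why: Partial reduction of a lactone to the lactol; the tetrahedral aluminate is stable at −78 °C, and the silyl ether and alkene are inert.

Step 8
Reactants: 17 (3R,4S,5R)-3-allyl-3-[2-(tert-butyldiphenylsilyloxy)ethyl]-4-methyl-5-(3,4,5-trimethoxyphenyl)oxolan-2-ol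
Product: 18 (1R,2S,3R)-3-[2-(tert-butyldiphenylsilyloxy)ethyl]-3-ethynyl-2-methyl-1-(3,4,5-trimethoxyphenyl)hex-5-en-1-ol
Conditions: dimethyl (1-diazo-2-oxopropyl)phosphonate, K2CO3, MeOH, 0 to 23 °C
Reagents that add atoms: dimethyl (1-diazo-2-oxopropyl)phosphonate, CC(=O)C(=[N+]=[N-])P(=O)(OC)OC
Why: Seyferth–Gilbert homologation with the Ohira–Bestmann reagent on the open hydroxy aldehyde in equilibrium with the lactol; the α-carbon is quaternary, so nothing can epimerise, and the C2 hydroxyl is set free for step 9.

Step 9
Reactants: 18 (1R,2S,3R)-3-[2-(tert-butyldiphenylsilyloxy)ethyl]-3-ethynyl-2-methyl-1-(3,4,5-trimethoxyphenyl)hex-5-en-1-ol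
Product: 19 methyl (2E)-2-[(3R,4S,5R)-3-allyl-3-[2-(tert-butyldiphenylsilyloxy)ethyl]-4-methyl-5-(3,4,5-trimethoxyphenyl)oxolan-2-ylidene]acetate
Conditions: PdCl2(MeCN)2 (cat.), p-benzoquinone, CO (1 atm), MeOH, 0 to 23 °C
Reagents that add atoms: carbon monoxide, [C-]#[O+]; methanol, CO
Why: Palladium-catalysed 5-exo-dig cyclisation–methoxycarbonylation of a 4-yn-1-ol: anti-oxypalladation by divalent palladium puts the metal trans to O1, and CO insertion and methanolysis with retention give the E β-alkoxyacrylate, with C6 on the C3a side. The geometry is kinetic; benzoquinone returns the metal to the divalent state.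

Step 10
Reactants: 19 methyl (2E)-2-[(3R,4S,5R)-3-allyl-3-[2-(tert-butyldiphenylsilyloxy)ethyl]-4-methyl-5-(3,4,5-trimethoxyphenyl)oxolan-2-ylidene]acetate
Product: 20 (2E)-2-[(3R,4S,5R)-3-allyl-3-[2-(tert-butyldiphenylsilyloxy)ethyl]-4-methyl-5-(3,4,5-trimethoxyphenyl)oxolan-2-ylidene]ethan-1-ol
Conditions: i-Bu2AlH (2.5 equiv), CH2Cl2, −78 °C; aq. KNaC4H4O6; Et3N-buffered handling
Reagents that add atoms: none
Why: 1,2-Reduction of a β-alkoxyacrylate to the 3-alkoxyallyl alcohol; no acid is present, so the double bond geometry should be retained.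

Step 11
Reactants: 20 (2E)-2-[(3R,4S,5R)-3-allyl-3-[2-(tert-butyldiphenylsilyloxy)ethyl]-4-methyl-5-(3,4,5-trimethoxyphenyl)oxolan-2-ylidene]ethan-1-ol
Product: 21 2-[(2E,3R,4S,5R)-3-allyl-2-(2-hydroxyethylidene)-4-methyl-5-(3,4,5-trimethoxyphenyl)oxolan-3-yl]ethan-1-ol
Conditions: Bu4NF, THF, 0 to 23 °C
Reagents that add atoms: none
Why: Fluoride cleavage of the silyl ether; after step 10 the enol ether is no longer a Michael acceptor and is inert to fluoride and alkoxide.

Step 12
Reactants: 21 2-[(2E,3R,4S,5R)-3-allyl-2-(2-hydroxyethylidene)-4-methyl-5-(3,4,5-trimethoxyphenyl)oxolan-3-yl]ethan-1-ol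
Product: 22 2-[(2E,3R,4S,5R)-3-allyl-4-methyl-2-(2-oxoethylidene)-5-(3,4,5-trimethoxyphenyl)oxolan-3-yl]acetaldehyde
Conditions: SO3·pyridine, DMSO, i-Pr2NEt, CH2Cl2, 0 °C
Reagents that add atoms: none
Why: Parikh–Doering oxidation of both primary alcohols in one operation; the medium stays basic throughout, which protects the acid-labile enol ether and the E geometry.

Step 13
Reactants: 22 2-[(2E,3R,4S,5R)-3-allyl-4-methyl-2-(2-oxoethylidene)-5-(3,4,5-trimethoxyphenyl)oxolan-3-yl]acetaldehyde
Product: 23 (2R,3S,3aR)-3a-allyl-6-hydroxy-3-methyl-2-(3,4,5-trimethoxyphenyl)-2,3,3a,4-tetrahydro-1-benzofuran-5(6H)-one (both C6 epimers)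
Conditions: 2-(pentafluorophenyl)-6,7-dihydro-5H-pyrrolo[2,1-c][1,2,4]triazol-2-ium tetrafluoroborate (cat.), i-Pr2NEt (cat.), CH2Cl2 (dilute, degassed), 23 °C
Reagents that add atoms: none
Why: Proposed new method: the carbene should add to the unhindered aliphatic C5 aldehyde rather than to the C6 carbonyl, which is a vinylogous formate deactivated by donation from O1, and proton transfer gives the Breslow enaminol, an acyl anion equivalent at C5. This carbon attacks the C6 carbonyl, held within reach by the E double bond and the quaternary C3a, and closes ring A by a 6-exo-trig addition that forms the C5–C6 bond; collapse of the adduct releases the carbene and α-hydroxy ketone 23. The closest known reaction type is the intramolecular crossed benzoin (acyloin) cyclisation of dialdehydes and keto aldehydes under thiazolium or triazolium catalysis; the new element is a β-alkoxy enal as acceptor. Its lower electrophilicity is offset by intramolecularity, and the Stetter mode is excluded because attack at C7a would make a four-membered ring. The new carbinol centre at C6 is uncontrolled and need not be controlled, since step 14 removes it, and the regioisomeric acyloin from the reverse polarity assignment would give the same dione. Only chemoselectivity is required: dilution suppresses intermolecular acyloin coupling, and a weak amine base with an acidic triazolium keeps enolate aldol closure of C4 onto C6 in check. C2, C3 and C3a are spectators.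

Step 14
Reactants: 23 (2R,3S,3aR)-3a-allyl-6-hydroxy-3-methyl-2-(3,4,5-trimethoxyphenyl)-2,3,3a,4-tetrahydro-1-benzofuran-5(6H)-one
Product: 25 (2R,3S,3aS)-3a-allyl-5-hydroxy-3-methyl-2-(3,4,5-trimethoxyphenyl)-3,3a-dihydro-1-benzofuran-6(2H)-one, via 1,2-dione 24 (not isolated)
Conditions: Dess–Martin periodinane, NaHCO3, CH2Cl2, 0 to 23 °C
Reagents that add atoms: none
Why: Oxidation of an α-hydroxy ketone to the 1,2-dione; 24 can enolise only toward C4 (C3a quaternary, C7 sp2) and should do so at once to the conjugated diosphenol.

Step 15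
Reactants: 25 (2R,3S,3aS)-3a-allyl-5-hydroxy-3-methyl-2-(3,4,5-trimethoxyphenyl)-3,3a-dihydro-1-benzofuran-6(2H)-one
Product: 26 (2R,3S,3aS)-3a-allyl-5-methoxy-3-methyl-2-(3,4,5-trimethoxyphenyl)-3,3a-dihydro-1-benzofuran-6(2H)-one
Conditions: Me2SO4, K2CO3, acetone, 23 to 50 °C
Reagents that add atoms: dimethyl sulfate, COS(=O)(=O)OC
Why: O-Alkylation of an acidic diosphenol with a hard methylating agent under mild base (Williamson type); no stereocentre is affected.

## Compound list

1 | 3,4,5-trimethoxybenzaldehyde | COc1cc(C=O)cc(OC)c1OC | starting material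
2 | cis-2-butene | C/C=C\C | starting material
3 | (Z)-crotylpotassium (not isolated) | [K]C/C=C\C | intermediate
4 | (Z)-crotylbis[(1S,2R,3S,5S)-isopinocampheyl]borane (not isolated) | C/C=C\CB([C@H]1C[C@H]2C[C@@H]([C@@H]1C)C2(C)C)[C@H]1C[C@H]2C[C@@H]([C@@H]1C)C2(C)C | intermediate
5 | (1R,2S)-2-methyl-1-(3,4,5-trimethoxyphenyl)but-3-en-1-ol | C=C[C@H](C)[C@@H](O)c1cc(OC)c(OC)c(OC)c1 | intermediate
6 | O,C-bis(9-borabicyclo[3.3.1]nonan-9-yl) adduct of 5 (not isolated) | C(C[C@H](C)[C@@H](OB1C2CCCC1CCC2)c1cc(OC)c(OC)c(OC)c1)B1C2CCCC1CCC2 | intermediate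
7 | (1R,2S)-2-methyl-1-(3,4,5-trimethoxyphenyl)butane-1,4-diol | OCC[C@H](C)[C@@H](O)c1cc(OC)c(OC)c(OC)c1 | intermediate
8 | (4S,5R)-4-methyl-5-(3,4,5-trimethoxyphenyl)oxolan-2-ol (not isolated) | OC1C[C@H](C)[C@H](c2cc(OC)c(OC)c(OC)c2)O1 | intermediate
9 | (4S,5R)-4-methyl-5-(3,4,5-trimethoxyphenyl)oxolan-2-one | O=C1C[C@H](C)[C@H](c2cc(OC)c(OC)c(OC)c2)O1 | intermediate
10 | 2-(tert-butyldiphenylsilyloxy)ethanol | OCCO[Si](c1ccccc1)(c1ccccc1)C(C)(C)C | starting material
11 | 2-(tert-butyldiphenylsilyloxy)ethyl trifluoromethanesulfonate | O=S(=O)(OCCO[Si](c1ccccc1)(c1ccccc1)C(C)(C)C)C(F)(F)F | intermediate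
12 | lithium enolate of 9 (not isolated) | [Li]OC1=C[C@H](C)[C@H](c2cc(OC)c(OC)c(OC)c2)O1 | intermediate
13 | (3S,4S,5R)-3-[2-(tert-butyldiphenylsilyloxy)ethyl]-4-methyl-5-(3,4,5-trimethoxyphenyl)oxolan-2-one | CC(C)(C)[Si](c1ccccc1)(c1ccccc1)OCC[C@@H]1C(=O)O[C@@H](c2cc(OC)c(OC)c(OC)c2)[C@H]1C | intermediate
14 | allyl bromide | C=CCBr | starting material
15 | lithium enolate of 13 (not isolated) | [Li]OC1=C(CCO[Si](c2ccccc2)(c2ccccc2)C(C)(C)C)[C@H](C)[C@H](c2cc(OC)c(OC)c(OC)c2)O1 | intermediate
16 | (3R,4S,5R)-3-allyl-3-[2-(tert-butyldiphenylsilyloxy)ethyl]-4-methyl-5-(3,4,5-trimethoxyphenyl)oxolan-2-one | C=CC[C@]1(CCO[Si](c2ccccc2)(c2ccccc2)C(C)(C)C)C(=O)O[C@@H](c2cc(OC)c(OC)c(OC)c2)[C@H]1C | intermediate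
17 | (3R,4S,5R)-3-allyl-3-[2-(tert-butyldiphenylsilyloxy)ethyl]-4-methyl-5-(3,4,5-trimethoxyphenyl)oxolan-2-ol (both anomers) | C=CC[C@]1(CCO[Si](c2ccccc2)(c2ccccc2)C(C)(C)C)C(O)O[C@@H](c2cc(OC)c(OC)c(OC)c2)[C@H]1C | intermediate
18 | (1R,2S,3R)-3-[2-(tert-butyldiphenylsilyloxy)ethyl]-3-ethynyl-2-methyl-1-(3,4,5-trimethoxyphenyl)hex-5-en-1-ol | C=CC[C@](CCO[Si](c1ccccc1)(c1ccccc1)C(C)(C)C)(C#C)[C@H](C)[C@@H](O)c1cc(OC)c(OC)c(OC)c1 | intermediate
19 | methyl (2E)-2-[(3R,4S,5R)-3-allyl-3-[2-(tert-butyldiphenylsilyloxy)ethyl]-4-methyl-5-(3,4,5-trimethoxyphenyl)oxolan-2-ylidene]acetate | C=CC[C@]1(CCO[Si](c2ccccc2)(c2ccccc2)C(C)(C)C)/C(=C\C(=O)OC)O[C@@H](c2cc(OC)c(OC)c(OC)c2)[C@H]1C | intermediate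
20 | (2E)-2-[(3R,4S,5R)-3-allyl-3-[2-(tert-butyldiphenylsilyloxy)ethyl]-4-methyl-5-(3,4,5-trimethoxyphenyl)oxolan-2-ylidene]ethan-1-ol | C=CC[C@]1(CCO[Si](c2ccccc2)(c2ccccc2)C(C)(C)C)/C(=C\CO)O[C@@H](c2cc(OC)c(OC)c(OC)c2)[C@H]1C | intermediate
21 | 2-[(2E,3R,4S,5R)-3-allyl-2-(2-hydroxyethylidene)-4-methyl-5-(3,4,5-trimethoxyphenyl)oxolan-3-yl]ethan-1-ol | C=CC[C@]1(CCO)/C(=C\CO)O[C@@H](c2cc(OC)c(OC)c(OC)c2)[C@H]1C | intermediate
22 | 2-[(2E,3R,4S,5R)-3-allyl-4-methyl-2-(2-oxoethylidene)-5-(3,4,5-trimethoxyphenyl)oxolan-3-yl]acetaldehyde | C=CC[C@]1(CC=O)/C(=C\C=O)O[C@@H](c2cc(OC)c(OC)c(OC)c2)[C@H]1C | intermediate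
23 | (2R,3S,3aR)-3a-allyl-6-hydroxy-3-methyl-2-(3,4,5-trimethoxyphenyl)-2,3,3a,4-tetrahydro-1-benzofuran-5(6H)-one (both C6 epimers) | C=CC[C@]12CC(=O)C(O)C=C1O[C@@H](c1cc(OC)c(OC)c(OC)c1)[C@H]2C | intermediate
24 | (2R,3S,3aR)-3a-allyl-3-methyl-2-(3,4,5-trimethoxyphenyl)-2,3,3a,4-tetrahydro-1-benzofuran-5,6-dione (not isolated) | C=CC[C@]12CC(=O)C(=O)C=C1O[C@@H](c1cc(OC)c(OC)c(OC)c1)[C@H]2C | intermediate
25 | (2R,3S,3aS)-3a-allyl-5-hydroxy-3-methyl-2-(3,4,5-trimethoxyphenyl)-3,3a-dihydro-1-benzofuran-6(2H)-one | C=CC[C@]12C=C(O)C(=O)C=C1O[C@@H](c1cc(OC)c(OC)c(OC)c1)[C@H]2C | intermediate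
26 | (2R,3S,3aS)-3a-allyl-5-methoxy-3-methyl-2-(3,4,5-trimethoxyphenyl)-3,3a-dihydro-1-benzofuran-6(2H)-one | C=CC[C@]12C=C(OC)C(=O)C=C1O[C@@H](c1cc(OC)c(OC)c(OC)c1)[C@H]2C | target

## Step count and risk

Total: 15 steps. Longest linear sequence: 14 steps (1 to 26 through steps 1–3 and 5–15; step 4 is a one-step side branch).

**Step 13 (key step, new method).**
- The vinylogous formate may be too poor an acceptor, so that intermolecular acyloin coupling of the aliphatic aldehyde or enolate aldol closure of C4 onto C6 overtakes ring closure.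
- The carbene may instead engage the enal, leading to internal redox and opening of ring B.
- The E geometry may be lost by nucleophile- or acid-promoted isomerisation before closure.
- The adduct gives up the conjugation of the vinylogous formate, so the closure may be reversible; base-mediated α-ketol transposition to the conjugated isomer would help, and converges in step 14.
- Fallback with known chemistry: from 22, reductive pinacol cyclisation with SmI2 in THF/t-BuOH at −78 °C joins the same two carbons and should give the ring A 5,6-diol F1. Oxidation of both carbinols of F1 (Dess–Martin periodinane, NaHCO3) then gives dione 24 and hence diosphenol 25, where the route is rejoined.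

**Step 9.**
- The alkenylpalladium intermediate carries palladium next to the quaternary carbon with its allyl group, so alkene insertion (a Heck-type cascade) may compete with CO capture.
- Protodepalladation followed by methanol addition to the enol ether is a second risk, as is slow oxypalladation at the hindered alkyne.
- Fallback: from 18, iodoetherification (I2, NaHCO3, MeCN) by anti addition should give the (E)-iodomethylene oxolane F2. Its methoxycarbonylation with Pd(PPh3)4, a zerovalent palladium complex, under CO in MeOH/Et3N proceeds with retention and returns to 19. This separates C–O from C–C bond formation and allows the CO pressure to be raised freely.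

**Step 12.**
- In 21 a free C5 hydroxyl sits next to an electron-rich enol ether, so trace acid can cause internal ketal formation or allylic ionisation at C6.
- The geometry may erode, or oxidation may stop at a hydroxy aldehyde that closes to a lactol.
- Fallback: from 20, oxidise the allylic alcohol alone (MnO2, CH2Cl2) to the silyl-protected E enal F3, cleave the silyl ether (Bu4NF buffered with AcOH) to hydroxy enal F4, and oxidise that (Dess–Martin periodinane, NaHCO3) to 22. The free C5 hydroxyl then never meets an electron-rich enol ether, only the much less basic vinylogous formate.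

**Step 8.**
- Ring opening of the hindered lactol may be slow, so the neopentyl aldehyde is engaged incompletely and the reagent decomposes first.
- Fallback: from 17, Wittig chloromethylenation (Ph3PCH2Cl chloride, NaN(SiMe3)2, THF) to the chloroalkene F5 (E/Z mixture), then double deprotonation–elimination with excess LiN(i-Pr)2 to return to alkynol 18.

## Further compounds

F1 | step 13 | (2R,3S,3aR)-3a-allyl-3-methyl-2-(3,4,5-trimethoxyphenyl)-2,3,3a,4,5,6-hexahydro-1-benzofuran-5,6-diol (diol stereoisomers) | C=CC[C@]12CC(O)C(O)C=C1O[C@@H](c1cc(OC)c(OC)c(OC)c1)[C@H]2C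
F2 | step 9 | (2E,3R,4S,5R)-3-allyl-3-[2-(tert-butyldiphenylsilyloxy)ethyl]-2-(iodomethylidene)-4-methyl-5-(3,4,5-trimethoxyphenyl)oxolane | C=CC[C@]1(CCO[Si](c2ccccc2)(c2ccccc2)C(C)(C)C)/C(=C\I)O[C@@H](c2cc(OC)c(OC)c(OC)c2)[C@H]1C
F3 | step 12 | (2E)-2-[(3R,4S,5R)-3-allyl-3-[2-(tert-butyldiphenylsilyloxy)ethyl]-4-methyl-5-(3,4,5-trimethoxyphenyl)oxolan-2-ylidene]acetaldehyde | C=CC[C@]1(CCO[Si](c2ccccc2)(c2ccccc2)C(C)(C)C)/C(=C\C=O)O[C@@H](c2cc(OC)c(OC)c(OC)c2)[C@H]1C
F4 | step 12 | (2E)-2-[(3R,4S,5R)-3-allyl-3-(2-hydroxyethyl)-4-methyl-5-(3,4,5-trimethoxyphenyl)oxolan-2-ylidene]acetaldehyde | C=CC[C@]1(CCO)/C(=C\C=O)O[C@@H](c2cc(OC)c(OC)c(OC)c2)[C@H]1C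
F5 | step 8 | (1R,2S,3R)-3-[2-(tert-butyldiphenylsilyloxy)ethyl]-3-(2-chloroethenyl)-2-methyl-1-(3,4,5-trimethoxyphenyl)hex-5-en-1-ol (E/Z mixture) | C=CC[C@](CCO[Si](c1ccccc1)(c1ccccc1)C(C)(C)C)(C=CCl)[C@H](C)[C@@H](O)c1cc(OC)c(OC)c(OC)c1
A1 | alternative 1 | 3a-allyl-5-methoxy-2-(3,4,5-trimethoxyphenyl)-1-benzofuran-6(3aH)-one, C3a as in the target | C=CC[C@]12C=C(OC)C(=O)C=C1OC(c1cc(OC)c(OC)c(OC)c1)=C2
A2 | alternative 1 | cyclopropane adduct fused across C2 and C3 of A1, methylene anti to allyl | C=CC[C@]12C=C(OC)C(=O)C=C1O[C@@]3(c4cc(OC)c(OC)c(OC)c4)C[C@@H]23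
A3 | alternative 2 | 4-allyl-4-[(1R,2S)-1-hydroxy-1-(3,4,5-trimethoxyphenyl)propan-2-yl]-2,6-dimethoxycyclohexa-2,5-dien-1-one | C=CCC1(C=C(OC)C(=O)C(OC)=C1)[C@H](C)[C@@H](O)c1cc(OC)c(OC)c(OC)c1
A4 | alternative 2 | cis-fused 7-methoxy-7,7a-dihydro form of the target (C7 of either configuration) | C=CC[C@]12C=C(OC)C(=O)C(OC)[C@H]1O[C@@H](c1cc(OC)c(OC)c(OC)c1)[C@H]2C
A5 | alternative 3 | 4-alkenyl-3-isopropoxy-4-methoxycyclobut-2-en-1-one carrying the allyl group and the silyloxy aryl side chain on the alkene terminus | C=CCC(=CC1(OC)C(=O)C=C1OC(C)C)[C@H](C)[C@@H](O[Si](C)(C)C(C)(C)C)c1cc(OC)c(OC)c(OC)c1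
A6 | alternative 3 | 6-allyl-3-isopropoxy-4-methoxycyclohexa-2,4-dienone with the silyloxy aryl side chain on C6 | C=CC[C@@]1(C=C(OC)C(OC(C)C)=CC1=O)[C@H](C)[C@@H](O[Si](C)(C)C(C)(C)C)c1cc(OC)c(OC)c(OC)c1
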